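## Structural features

The target is a para-terphenyl whose central benzene ring (ring B, C1' to C6') is fully substituted: 4-hydroxyphenyl rings A and C sit at C1' and C4', free hydroxyls at C2' and C3', and benzoate esters at C5' and C6'. The molecule is achiral, and the only stereocentres that appear on the way, besides the bridgeheads of 8, are the two adjacent ring-fusion carbons of 8 and 9 (the future C5' and C6'), which are cis and vanish on aromatization. The fragile groups are the two aryl benzoates, which alkoxide, hydroxide or amines would cleave, and the electron-rich free catechol at C2'/C3', which air oxidizes to the ortho-quinone, fastest in base, so the last operations have to be neutral and reductive. Each ester oxygen is meta to the nearest free hydroxyl with an aryl-bearing carbon in between, so the benzoates have no neighbouring hydroxyl to migrate to once they are in place. The real difficulty is twofold: a hexasubstituted benzene flanked by two aryl rings has to be built, and the catechol units C2'/C3' and C5'/C6', equivalent in the symmetrical tetraol, have to be told apart. The key step exploits the fact that C1'-C2'-C3'-C4' is a 1,4-diaryl-2,3-dioxygenated butadiene, held s-cis in the thiophene dioxide 6, while C5'-C6' is a cis-dioxygenated two-carbon unit supplied by 7. The two catechols thus come from different reagents and carry different oxygen substituents (benzyl ethers against a cyclic carbonate) from the moment ring B is formed.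

## Logic of the disconnections

**14 to 13.** The four phenolic O-benzyl bonds are cut last. One neutral hydrogenolysis then frees all four phenols, including the oxidation-prone catechol, under conditions that aryl esters tolerate. The gain is a single protecting group for every phenol from the first step onward. The forward step must spare two aryl benzoates and be worked up without air or base.

**13 to 10 and 11 (through 12).** The two ester bonds O5'-C(=O) and O6'-C(=O) are cut, which releases two molecules of 11, and the freed catechol oxygens are tied together through one carbonyl carbon. These two oxygens therefore travel through the synthesis as a cyclic carbonate, and acylation can only occur at O5' and O6'. The gain is that the regiochemistry of benzoylation stops being a selectivity question. The demand is that 12, a tetra-oxygenated catechol, is acylated twice in the same flask without meeting air.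

**10 to 9.** Hydrogen is added back at C5' and C6'. This turns the arene into the cyclohexa-1,3-diene that a cycloaddition with extrusion delivers. The two sp3 centres are cis and the compound is meso, so no stereochemical problem is created. The forward dehydrogenation must be faster than ionization of the allylic C-O bonds.

**9 to 6 and 7.** C4'-C5' and C6'-C1' are cut and a sulfonyl bridge is put back between C1' and C4'. Ring B then maps onto a symmetric diene and a symmetric dienophile, so there is no regiochemistry and the two catechols are differentiated from the start. All six substituents of ring B are assembled in one step. The demand is a thermal cycloaddition of a hindered diene with a sluggish dienophile at a temperature that 9 survives.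

**6 to 5.** The two enol O-benzyl bonds are cut. Using the same benzyl group as on rings A and C allows one final deprotection. The forward step must alkylate oxygen and not the aryl-bearing carbons of the ambident sulfonyl enolate, and Mitsunobu conditions are chosen for that reason.

**5 to 3 and 4.** C1'-C2' and C3'-C4' (thiophene C2-C3 and C4-C5) are cut. The C2'-C3' bond with both oxygens is bought in 4, while 3 supplies both benzylic nucleophiles and the sulfonyl group that later leaves. The pieces are symmetric and cheap. The demand is a double Claisen condensation driven by dienolate formation.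

**3 to 1.** The two benzylic C-S bonds are cut, which divides the sulfone into two molecules of 1 and a one-sulfur reagent that already stands at the sulfone oxidation level. This saves a separate sulfide oxidation. The demand is two successive S-alkylations by a reactive benzylic chloride, the second on the sulfinate 2 formed in the flask.

## Other disconnections considered

Alternative 1: Three ring bonds are cut at once (C5'-C6', C1'-C2', C3'-C4'), so ring B falls into three alkynes. Two aryl ynol ether units are joined through their oxygens by a di-tert-butylsilylene bridge in A2, and the third alkyne is di-tert-butoxyethyne A3. In the forward direction RhCl(PPh3)3 (monovalent rhodium) would couple the tethered alkynes of A2 to a rhodacyclopentadiene and insert A3 to give the benzodioxasilole A1.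
- In its favour, the ring would be born aromatic, so there is no dehydrogenation and no fragile dihydro intermediate; on this point it is better than the chosen plan. The catechols are differentiated from the outset (silylene on O5'/O6', tert-butyl ethers on O2'/O3'), which equals the chosen plan, and the assembly is more convergent.
- Against it, siloxyalkynes are stable only with bulky silyl groups, and the ynolate precursors of A2 can silylate on carbon. A3 fragments on gentle warming with loss of its tert-butyl groups. A fully substituted, electron-rich monoalkyne would have to insert to form a hexasubstituted benzene. Three different deprotections (fluoride, acid, hydrogenolysis) would surround the benzoylation.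
- In comparison, the elementary steps have precedent in diyne-alkyne cyclotrimerization, but not with three oxygen-substituted alkynes, whereas the chosen plan joins two stable, symmetric partners. In step economy, roughly four steps to A2 and A3 and about five after A1 make it no shorter than the chosen seven.

Alternative 2: The C5'-O and C6'-O bonds of the benzoates are cut, which leads back to the ortho-diketone A5 with the benzoyl carbons bonded directly to ring B. In the forward direction CF3CO3H buffered with Na2HPO4 would carry out two Baeyer-Villiger oxidations with migration of ring B to give A4, which is the same compound as 13.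
- In its favour, A5 should be available from diene 6 and dibenzoylacetylene A6 by cycloaddition and loss of the sulfonyl bridge, which gives the arene directly. The benzoates would be created in their final form, so carbonate cleavage and acylation fall away. The migrating group is the more electron-rich, para-oxygenated aryl, as the Criegee rearrangement requires. The sequence through 6, A5 and A4 to 14 would be six steps, one fewer than the chosen plan; it is better in step economy and in having no dihydro intermediate.
- Against it, the strongest common peracid would meet four benzyl ethers and three electron-rich alkoxyarene rings, so ring hydroxylation and benzylic oxidation would compete. Both carbonyls of A5 are flanked by two ortho substituents and twisted, so peracid addition should be slow exactly where over-oxidation threatens. Any phenyl migration would give a phenyl ester that cannot be corrected.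
- In comparison, the catechols are differentiated equally well. The chosen plan is mild and ionic after the cycloaddition and accepts one more step in exchange for functional-group safety.

Alternative 3: C6'-C1' and C3'-C4' are cut, which divides ring B into two identical arylpyruvate units A8. In the forward direction NaOMe would promote two Claisen-type acylations, each benzylic carbon attacking the ester carbonyl of the other molecule, to give after tautomerization the dihydroxyquinone A7.
- In its favour, it is the shortest way to the terphenyl core, from one component, with all four ring oxygens in place at a usable oxidation level, and it mirrors the biosynthesis. In steps to ring B it is better than the chosen plan.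
- Against it, the ketone carbonyl of A8 is more electrophilic than its ester carbonyl, so aldol-type dimerization followed by lactonization is expected to compete. After reduction of A7 to the tetrol A9 the four hydroxyls are equivalent, yet the target needs benzoates on one ortho pair only. That would require statistical acylation or extra protection steps, with acyl migration between neighbouring oxygens as a further hazard.
- In comparison, the chosen plan brings the two catechols in from different reagents, so this symmetry problem never arises. On paper the total length is about equal, and selectivity is the weaker point of this alternative.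

Key step: step 4

Remark on the chemistry: bridged adduct 8 is drawn as the endo isomer; the endo/exo question is immaterial because either isomer gives the same meso diene 9 once the sulfonyl bridge is lost.

## Route

Step 1
Reactants: 1 4-(benzyloxy)benzyl chloride (2 equiv, both incorporated)
Product: 3 bis[4-(benzyloxy)benzyl] sulfone, via benzylic sulfinate sodium salt 2 (not isolated)
Conditions: 1 (2.0 equiv), HOCH2SO2Na·2H2O (1.0 equiv), K2CO3 (1.5 equiv), Bu4NBr (cat.), DMF, rt then 60 °C
Reagents that add atoms: sodium hydroxymethanesulfinate (Rongalite), [Na+].[O-]S(=O)CO; 4-(benzyloxy)benzyl chloride (second equivalent of 1), ClCc1ccc(OCc2ccccc2)cc1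
Why: Two molecules of 1 are joined through one sulfur: Rongalite acts as a sulfoxylate equivalent, S-benzylation by the first molecule of 1 followed by base-induced loss of formaldehyde gives sulfinate 2, and S-benzylation of 2 by the second molecule of 1 gives the sulfone (one-pot synthesis of symmetrical dibenzyl sulfones from benzyl halides). Any O-benzyl sulfinate ester of this ionizable benzyl group should rearrange to the sulfone on warming.

Step 2
Reactants: 3 bis[4-(benzyloxy)benzyl] sulfone; 4 diethyl oxalate
Product: 5 3,4-dihydroxy-2,5-bis[4-(benzyloxy)phenyl]thiophene 1,1-dioxide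
Conditions: KOtBu (2.5 equiv), THF, 0 °C to reflux; then 1 M HCl, 0 °C
Reagents that add atoms: none
Why: Hinsberg-type double Claisen condensation: each sulfonyl-stabilized benzylic carbanion acylates one ester carbonyl of 4, the second acylation closing the five-membered ring. Formation of the dienolate of 5 drives the equilibria, and this condensation is established for dibenzyl sulfones.

Step 3
Reactants: 5 3,4-dihydroxy-2,5-bis[4-(benzyloxy)phenyl]thiophene 1,1-dioxide
Product: 6 3,4-bis(benzyloxy)-2,5-bis[4-(benzyloxy)phenyl]thiophene 1,1-dioxide
Conditions: BnOH (2.5 equiv), PPh3 (2.5 equiv), DIAD (2.5 equiv), THF, 0 °C to rt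
Reagents that add atoms: benzyl alcohol, OCc1ccccc1
Why: Mitsunobu etherification, once on each enol: the acidic bis-enol (the enol form of a beta-keto sulfone) protonates the betaine and its anion attacks the benzyloxyphosphonium ion through oxygen, as tetronic acids and cyclic 1,3-diones do. This avoids the C-benzylation at the aryl-bearing carbons that a benzyl halide with carbonate base could give.

Step 4
Reactants: 6 3,4-bis(benzyloxy)-2,5-bis[4-(benzyloxy)phenyl]thiophene 1,1-dioxide; 7 vinylene carbonate
Product: 9 (3aR,7aS)-5,6-bis(benzyloxy)-4,7-bis[4-(benzyloxy)phenyl]-3a,7a-dihydro-1,3-benzodioxol-2-one (cis-fused meso compound), via bridged sulfone cycloadduct 8 (not isolated)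
Conditions: 7 (10 equiv), BHT (cat.), o-dichlorobenzene, 150 °C, sealed tube, Ar, acid-free glassware
Reagents that add atoms: none
Why: The C2=C3-C4=C5 diene of 6 and the C=C of 7 combine in a concerted suprafacial [4+2] cycloaddition that forms C4'-C5' and C6'-C1' together and gives the 7-thiabicyclo[2.2.1]hept-2-ene 7,7-dioxide 8. At the reaction temperature 8 loses SO2 by a retro-cheletropic reaction, which makes the sequence irreversible and leaves cyclohexa-1,3-diene 9. The closest known reaction type is the Diels-Alder reaction of tetrasubstituted thiophene 1,1-dioxides (and of cyclopentadienones) with alkenes followed by extrusion, with vinylene carbonate as a cis-enediol dienophile. Ring B is therefore closed by an intermolecular two-bond cycloaddition, and the bridging sulfone ring formed with it is opened again in the same flask. The new stereocentres C3a and C7a are cis because the Z geometry locked in the five-membered carbonate is transferred suprafacially; 9 is meso, and endo or exo approach gives the same compound once the bridge is gone. No regio- or facial selectivity is needed, since each partner has a mirror plane between its reacting termini. What is needed is chemoselectivity: cycloaddition must outrun decomposition of the diene, polymerization of 7 and loss of the allylic carbonate oxygen from 9. The fully substituted diene cannot dimerize, the excess of 7 raises the rate, BHT suppresses radical polymerization, and a neutral medium denies the carbonate both ionization and base-induced anti-elimination.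

Step 5
Reactants: 9 (3aR,7aS)-5,6-bis(benzyloxy)-4,7-bis[4-(benzyloxy)phenyl]-3a,7a-dihydro-1,3-benzodioxol-2-one
Product: 10 5,6-bis(benzyloxy)-4,7-bis[4-(benzyloxy)phenyl]-1,3-benzodioxol-2-one
Conditions: crude 9 after removal of excess 7; DDQ (1.1 equiv), PhMe, 0 °C to rt
Reagents that add atoms: none
Why: DDQ dehydrogenation of a cyclohexadiene: hydride abstraction from the allylic, oxygen-bearing C3a-H gives a cation delocalized over the dialkoxy-diaryl pentadienyl system, and loss of the C7a proton aromatizes. Aryl and enol benzyl ethers are inert to DDQ at room temperature, and the reduced quinone precipitates from toluene, which keeps the solution near neutral.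

Step 6
Reactants: 10 5,6-bis(benzyloxy)-4,7-bis[4-(benzyloxy)phenyl]-1,3-benzodioxol-2-one; 11 benzoyl chloride (2 equiv incorporated)
Product: 13 4,5-bis(benzyloxy)-3,6-bis[4-(benzyloxy)phenyl]-1,2-phenylene dibenzoate, via catechol 12 (not isolated)
Conditions: K2CO3 (0.2 equiv), degassed MeOH/THF, rt, Ar; evaporate, azeotrope with PhMe; then 11 (3 equiv), pyridine (4 equiv), DMAP (cat.), CH2Cl2, 0 °C to rt
Reagents that add atoms: benzoyl chloride (second equivalent of 11), O=C(Cl)c1ccccc1
Why: Base-catalysed methanolysis opens the strained cyclic aryl carbonate, the only electrophile present, to catechol 12 and dimethyl carbonate. DMAP-catalysed O-acylation by two molecules of 11 then places one benzoate on each of the only free hydroxyls, O5' and O6', before the electron-rich catechol can meet air.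

Step 7
Reactants: 13 4,5-bis(benzyloxy)-3,6-bis[4-(benzyloxy)phenyl]-1,2-phenylene dibenzoate
Product: 14 4,5-dihydroxy-3,6-bis(4-hydroxyphenyl)-1,2-phenylene dibenzoate (the target; benzoates on C5' and C6')
Conditions: H2 (1 atm), 10% Pd/C, EtOAc/THF, rt; filtration and concentration under Ar
Reagents that add atoms: none
Why: Heterogeneous catalytic hydrogenolysis cleaves the four aryl benzyl ethers while aryl benzoates are inert under neutral, alcohol-free conditions. No stereocentre is involved, and the esters cannot migrate to the meta hydroxyls.

## Compound list

1 | 4-(benzyloxy)benzyl chloride | ClCc1ccc(OCc2ccccc2)cc1 | starting material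
2 | sodium [4-(benzyloxy)phenyl]methanesulfinate | [Na+].[O-]S(=O)Cc1ccc(OCc2ccccc2)cc1 | intermediate (not isolated)
3 | bis[4-(benzyloxy)benzyl] sulfone | O=S(=O)(Cc1ccc(OCc2ccccc2)cc1)Cc1ccc(OCc2ccccc2)cc1 | intermediate
4 | diethyl oxalate | CCOC(=O)C(=O)OCC | starting material
5 | 3,4-dihydroxy-2,5-bis[4-(benzyloxy)phenyl]thiophene 1,1-dioxide | O=S1(=O)C(c2ccc(OCc3ccccc3)cc2)=C(O)C(O)=C1c1ccc(OCc2ccccc2)cc1 | intermediate
6 | 3,4-bis(benzyloxy)-2,5-bis[4-(benzyloxy)phenyl]thiophene 1,1-dioxide | O=S1(=O)C(c2ccc(OCc3ccccc3)cc2)=C(OCc2ccccc2)C(OCc2ccccc2)=C1c1ccc(OCc2ccccc2)cc1 | intermediate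
7 | vinylene carbonate (1,3-dioxol-2-one) | O=C1OC=CO1 | starting material
8 | endo, 5,6-cis 2,3-bis(benzyloxy)-1,4-bis[4-(benzyloxy)phenyl]-7-thiabicyclo[2.2.1]hept-2-ene-5,6-diyl carbonate 7,7-dioxide | O=C1O[C@@H]2[C@H](O1)[C@]3(c1ccc(OCc4ccccc4)cc1)C(OCc1ccccc1)=C(OCc1ccccc1)[C@@]2(c1ccc(OCc2ccccc2)cc1)S3(=O)=O | intermediate (not isolated)
9 | (3aR,7aS)-5,6-bis(benzyloxy)-4,7-bis[4-(benzyloxy)phenyl]-3a,7a-dihydro-1,3-benzodioxol-2-one (cis-fused meso compound) | O=C1O[C@@H]2[C@H](O1)C(c1ccc(OCc3ccccc3)cc1)=C(OCc1ccccc1)C(OCc1ccccc1)=C2c1ccc(OCc2ccccc2)cc1 | intermediate
10 | 5,6-bis(benzyloxy)-4,7-bis[4-(benzyloxy)phenyl]-1,3-benzodioxol-2-one | O=C1Oc2c(O1)c(-c1ccc(OCc3ccccc3)cc1)c(OCc1ccccc1)c(OCc1ccccc1)c2-c1ccc(OCc2ccccc2)cc1 | intermediate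
11 | benzoyl chloride | O=C(Cl)c1ccccc1 | starting material
12 | 4,5-bis(benzyloxy)-3,6-bis[4-(benzyloxy)phenyl]benzene-1,2-diol | Oc1c(O)c(-c2ccc(OCc3ccccc3)cc2)c(OCc2ccccc2)c(OCc2ccccc2)c1-c1ccc(OCc2ccccc2)cc1 | intermediate (not isolated)
13 | 4,5-bis(benzyloxy)-3,6-bis[4-(benzyloxy)phenyl]-1,2-phenylene dibenzoate | O=C(Oc1c(OC(=O)c2ccccc2)c(-c2ccc(OCc3ccccc3)cc2)c(OCc2ccccc2)c(OCc2ccccc2)c1-c1ccc(OCc2ccccc2)cc1)c1ccccc1 | intermediate
14 | 4,5-dihydroxy-3,6-bis(4-hydroxyphenyl)-1,2-phenylene dibenzoate | O=C(Oc1c(OC(=O)c2ccccc2)c(-c2ccc(O)cc2)c(O)c(O)c1-c1ccc(O)cc1)c1ccccc1 | target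

## Step count and least certain steps

Total step count: 7. Longest linear sequence: 7 steps (1 to 3 to 5 to 6 to 9 to 10 to 13 to 14); 4, 7 and 11 are purchased.

**Step 4 (key step).** The cycloaddition may be too slow at temperatures the product tolerates, because the diene termini carry aryl groups and the diene is donor-substituted. Thermal loss of the allylic carbonate oxygen with aromatization to a phenol, or polymerization of the dienophile, would then dominate.
Fallback, from 1, returning at 9: the diene is rebuilt as its carbon analogue, a cyclopentadienone, which is a far more reactive diene and extrudes CO instead of SO2.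
- Double alkylation of tosylmethyl isocyanide with two equivalents of 1 (NaH, DMSO/Et2O) should give 1,1'-(2-isocyano-2-tosylpropane-1,3-diyl)bis[4-(benzyloxy)benzene] F1.
- Acid hydrolysis (aqueous HCl, CH2Cl2/Et2O) should give 1,3-bis[4-(benzyloxy)phenyl]propan-2-one F2.
- Claisen condensation of F2 with 4 (NaOEt, EtOH, reflux; then 1 M HCl) should close 3,4-dihydroxy-2,5-bis[4-(benzyloxy)phenyl]cyclopenta-2,4-dien-1-one F3, drawn as the bis-enol of the 1,2,4-trione.
- O-Benzylation as in step 3 (BnOH, PPh3, DIAD) should give 3,4-bis(benzyloxy)-2,5-bis[4-(benzyloxy)phenyl]cyclopenta-2,4-dien-1-one F4.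
- F4 and 7 in toluene at 110 °C should give the endo 2,3-bis(benzyloxy)-1,4-bis[4-(benzyloxy)phenyl]-7-oxobicyclo[2.2.1]hept-2-ene-5,6-diyl carbonate F5, which loses CO on further warming (xylene, 140 °C) to give 9.

**Step 5.** The acidic reduced quinone may promote ionization of the allylic carbonate, assisted by the neighbouring benzyloxy enol ether. Aromatization by elimination would then compete with hydride transfer and one ring oxygen would be lost.
Fallback, from 9, returning at 12: the carbonate is removed before oxidation, so the leaving group becomes a hydroxyl and the oxidation becomes an alcohol oxidation. Methanolysis (K2CO3 cat., MeOH/THF, 0 °C) should give (1R,2S)-4,5-bis(benzyloxy)-3,6-bis[4-(benzyloxy)phenyl]cyclohexa-3,5-diene-1,2-diol F6. Oxidation of one allylic hydroxyl (Dess-Martin periodinane, pyridine, CH2Cl2, 0 °C) followed by enolization of the hydroxy dienone should give 12. An aqueous Na2S2O4 wash would return any over-oxidized material to 12, which is benzoylated as in the second half of step 6.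

**Step 3.** Benzylation could occur on carbon of the ambident sulfonyl enolate, or the second etherification of the less acidic mono-ether could stall.
Fallback, from 5, returning at 6: the C-O bonds are made by substitution at ring carbon instead of alkylation at oxygen. POCl3 with catalytic DMF should convert 5 into 3,4-dichloro-2,5-bis[4-(benzyloxy)phenyl]thiophene 1,1-dioxide F7. Sodium benzyloxide (from BnOH and NaH, THF, 0 °C) should then replace both chlorides by addition-elimination at the carbons beta to the sulfone, giving 6.

**Step 7.** The two flanked benzyl ethers at C2' and C3' may cleave slowly, and the liberated catechol may oxidize in air during work-up.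
Fallback, from 13, returning at 14: Lewis-acid debenzylation replaces hydrogenolysis. BCl3 with pentamethylbenzene as cation scavenger (CH2Cl2, -78 °C) cleaves aryl benzyl ethers while sparing aryl esters, and the work-up is acidic and non-oxidizing. It makes no new compound (F0).

## Further compounds

F1 | step 4 | 1,1'-(2-isocyano-2-tosylpropane-1,3-diyl)bis[4-(benzyloxy)benzene] | [C-]#[N+]C(Cc1ccc(OCc2ccccc2)cc1)(Cc1ccc(OCc2ccccc2)cc1)S(=O)(=O)c1ccc(C)cc1
F2 | step 4 | 1,3-bis[4-(benzyloxy)phenyl]propan-2-one | O=C(Cc1ccc(OCc2ccccc2)cc1)Cc1ccc(OCc2ccccc2)cc1
F3 | step 4 | 3,4-dihydroxy-2,5-bis[4-(benzyloxy)phenyl]cyclopenta-2,4-dien-1-one | O=C1C(c2ccc(OCc3ccccc3)cc2)=C(O)C(O)=C1c1ccc(OCc2ccccc2)cc1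
F4 | step 4 | 3,4-bis(benzyloxy)-2,5-bis[4-(benzyloxy)phenyl]cyclopenta-2,4-dien-1-one | O=C1C(c2ccc(OCc3ccccc3)cc2)=C(OCc2ccccc2)C(OCc2ccccc2)=C1c1ccc(OCc2ccccc2)cc1
F5 | step 4 | endo, 5,6-cis 2,3-bis(benzyloxy)-1,4-bis[4-(benzyloxy)phenyl]-7-oxobicyclo[2.2.1]hept-2-ene-5,6-diyl carbonate | O=C1O[C@@H]2[C@H](O1)[C@]3(c1ccc(OCc4ccccc4)cc1)C(OCc1ccccc1)=C(OCc1ccccc1)[C@@]2(c1ccc(OCc2ccccc2)cc1)C3=O
F6 | step 5 | (1R,2S)-4,5-bis(benzyloxy)-3,6-bis[4-(benzyloxy)phenyl]cyclohexa-3,5-diene-1,2-diol | O[C@@H]1[C@H](O)C(c2ccc(OCc3ccccc3)cc2)=C(OCc2ccccc2)C(OCc2ccccc2)=C1c1ccc(OCc2ccccc2)cc1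
F7 | step 3 | 3,4-dichloro-2,5-bis[4-(benzyloxy)phenyl]thiophene 1,1-dioxide | O=S1(=O)C(c2ccc(OCc3ccccc3)cc2)=C(Cl)C(Cl)=C1c1ccc(OCc2ccccc2)cc1
F0 | step 7 | none | none
A1 | alternative 1 | 4,7-bis[4-(benzyloxy)phenyl]-5,6-di-tert-butoxy-2,2-di-tert-butyl-1,3,2-benzodioxasilole | CC(C)(C)[Si]1(C(C)(C)C)Oc2c(O1)c(-c1ccc(OCc3ccccc3)cc1)c(OC(C)(C)C)c(OC(C)(C)C)c2-c1ccc(OCc2ccccc2)cc1
A2 | alternative 1 | di-tert-butylbis{[4-(benzyloxy)phenyl]ethynyloxy}silane | CC(C)(C)[Si](OC#Cc1ccc(OCc2ccccc2)cc1)(OC#Cc1ccc(OCc2ccccc2)cc1)C(C)(C)C
A3 | alternative 1 | di-tert-butoxyethyne | CC(C)(C)OC#COC(C)(C)C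
A4 | alternative 2 | 4,5-bis(benzyloxy)-3,6-bis[4-(benzyloxy)phenyl]-1,2-phenylene dibenzoate (identical with 13) | O=C(Oc1c(OC(=O)c2ccccc2)c(-c2ccc(OCc3ccccc3)cc2)c(OCc2ccccc2)c(OCc2ccccc2)c1-c1ccc(OCc2ccccc2)cc1)c1ccccc1
A5 | alternative 2 | 1,2-dibenzoyl-4,5-bis(benzyloxy)-3,6-bis[4-(benzyloxy)phenyl]benzene | O=C(c1ccccc1)c1c(C(=O)c2ccccc2)c(-c2ccc(OCc3ccccc3)cc2)c(OCc2ccccc2)c(OCc2ccccc2)c1-c1ccc(OCc2ccccc2)cc1
A6 | alternative 2 | 1,4-diphenylbut-2-yne-1,4-dione | O=C(C#CC(=O)c1ccccc1)c1ccccc1
A7 | alternative 3 | 2,5-dihydroxy-3,6-bis[4-(benzyloxy)phenyl]-1,4-benzoquinone | O=C1C(O)=C(c2ccc(OCc3ccccc3)cc2)C(=O)C(O)=C1c1ccc(OCc2ccccc2)cc1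
A8 | alternative 3 | methyl 3-[4-(benzyloxy)phenyl]-2-oxopropanoate | COC(=O)C(=O)Cc1ccc(OCc2ccccc2)cc1
A9 | alternative 3 | 3,6-bis[4-(benzyloxy)phenyl]benzene-1,2,4,5-tetrol | Oc1c(O)c(-c2ccc(OCc3ccccc3)cc2)c(O)c(O)c1-c1ccc(OCc2ccccc2)cc1
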